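**Plan** (atom numbers follow the caryophyllane numbering of the bicyclo[7.2.0]undecane part: C1/C9 = cyclobutane CH next to CMe2 (C11)/CH2 (C10), C2–C3 = ring CH2–CH2, C4 = carbon with CH3 and the pyran O, C5 = pyran CH, C8 = carbon with the exocyclic CH2)
1. Retrosynthesis: a retro-hetero-Diels–Alder cut of O–C4 and C5–CH2 opens the dihydropyran to (−)-β-caryophyllene and the α-methylene trione of a C-trimethylated acylphloroglucinol; the nine-membered ring is then cut at C2–C3, the chain at C7–C8, and the cyclobutane at C1–C11/C9–C10.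
2. Enabling feature: with the pyran opened, C3 is the primary allylic carbon of the E-C4=C5 alkene and C2 is a CH2 on cyclobutane carbon C1, so a traceless sulfone on C2 can close the ring by SN2; the trans-fused cyclobutane (C1, C9, C10, C11), sp2 C8 and the E-alkene leave only six rotors in the chain.
3. Forward order: cyclobutane by [2+2] photocycloaddition, chain attached at C8, nine-membered ring closed at C2–C3, sulfone removed, pyran ring last by oxidative hetero-Diels–Alder with the dearomatized acylphloroglucinol (its six-membered ring comes from phloroglucinol).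
4. Stereochemistry: C9 from the menthyloxy-directed face of the photocycloaddition; C1 by base epimerization to the trans cyclobutane; E-C4=C5 from E-selective SeO2 oxidation; C4/C5 from suprafacial addition to the outer face of the E-cycloalkene in its major conformer; the acyl stereocentre from (S)-2-methylbutanoic acid.

Key step: step 10

Assumption: (5R)-5-(l-menthyloxy)furan-2(5H)-one is taken as a purchasable chiral butenolide (otherwise it is one acetalization from 5-hydroxyfuran-2(5H)-one and l-menthol).

**Step 1**
Reactants: 1 5-bromo-2-methylpent-2-ene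
Product: 2 (2E)-5-bromo-2-methylpent-2-en-1-ol
Conditions: SeO2 (0.5 equiv), t-BuOOH (2 equiv), salicylic acid (0.1 equiv), CH2Cl2, rt
Reagents that add atoms: tert-butyl hydroperoxide CC(C)(C)OO (terminal oxygen source); selenium dioxide O=[Se]=O (transfers the oxygen)
Why: Allylic oxidation by SeO2 (ene reaction, then [2,3]-sigmatropic shift) attacks the E-methyl group of the trisubstituted alkene, which sets the E geometry of the future C4=C5 alkene, while the homoallylic bromide is inert.

**Step 2**
Reactants: 2 (2E)-5-bromo-2-methylpent-2-en-1-ol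
Product: 3 [(2E)-5-bromo-2-methylpent-2-en-1-yl]oxy(tert-butyl)dimethylsilane
Conditions: TBSCl, imidazole, CH2Cl2, 0 °C to rt
Reagents that add atoms: tert-butyldimethylsilyl chloride CC(C)(C)[Si](C)(C)Cl
Why: Standard silylation of a primary allylic alcohol gives an ether that survives Grignard formation and the Wittig reaction.

**Step 3**
Reactants: 4 (5R)-5-[(1R,2S,5R)-menthyloxy]furan-2(5H)-one; 5 isobutene
Product: 6 (1S,4R,5S)-6,6-dimethyl-4-[(1R,2S,5R)-menthyloxy]-3-oxabicyclo[3.2.0]heptan-2-one
Conditions: isobutene (20 equiv), acetone (solvent and sensitizer), hν (medium-pressure Hg lamp, Pyrex), −40 °C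
Reagents that add atoms: none
Why: Acetone-sensitized enone–alkene [2+2] photocycloaddition, in which the five-membered ring enforces the cis ring fusion, isobutene should add head-to-tail (CMe2 on the β-carbon, as with cyclic enones) and from the face anti to the menthyloxy group, which sets C9 (and, for the moment, C1).

**Step 4**
Reactants: 6 (1S,4R,5S)-6,6-dimethyl-4-[(1R,2S,5R)-menthyloxy]-3-oxabicyclo[3.2.0]heptan-2-one
Product: 8 (1S,2R)-2-formyl-3,3-dimethylcyclobutane-1-carboxylic acid, via lithium cis-formyl carboxylate 7 (not isolated)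
Conditions: LiOH·H2O (3 equiv), THF/H2O 2:1, 0 °C to rt; then 1 M HCl to pH 2, 0 °C; the acid is taken into aqueous NaHCO3 to leave any cis lactol behind
Reagents that add atoms: lithium hydroxide [Li+].[OH-]
Why: Hydroxide opens the pseudo-ester (acylated lactol acetal) to menthol and the formyl carboxylate, and in the basic medium the only enolizable centre, the formyl-bearing C1 (C9 sits next to a carboxylate), should epimerize to the more stable trans-1,2-disubstituted cyclobutane, so that C1 and C9 now have the configuration of the target.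

**Step 5**
Reactants: 8 (1S,2R)-2-formyl-3,3-dimethylcyclobutane-1-carboxylic acid
Product: 9 (1S,2R)-3,3-dimethyl-2-[(phenylsulfanyl)methyl]cyclobutane-1-carboxylic acid
Conditions: PhSH (1.1 equiv), Et3SiH (2 equiv), CF3CO2H (5 equiv), CH2Cl2, 0 °C to rt
Reagents that add atoms: thiophenol Sc1ccccc1
Why: Reductive thioetherification, in which the acid-generated thionium ion from the aldehyde and thiophenol is reduced by Et3SiH (ionic hydrogenation) while the carboxylic acid and both stereocentres are unaffected.

**Step 6**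
Reactants: 9 (1S,2R)-3,3-dimethyl-2-[(phenylsulfanyl)methyl]cyclobutane-1-carboxylic acid
Product: 10 (1S,2R)-3,3-dimethyl-2-[(phenylsulfonyl)methyl]cyclobutane-1-carboxylic acid
Conditions: 30% H2O2 (3 equiv), Na2WO4·2H2O (2 mol %), MeOH, rt to 50 °C
Reagents that add atoms: hydrogen peroxide OO
Why: Tungstate-catalysed peroxide oxidation takes the sulfide to the sulfone before any alkene is present.

**Step 7**
Reactants: 10 (1S,2R)-3,3-dimethyl-2-[(phenylsulfonyl)methyl]cyclobutane-1-carboxylic acid; 3 [(2E)-5-bromo-2-methylpent-2-en-1-yl]oxy(tert-butyl)dimethylsilane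
Product: 13 (4E)-6-[(tert-butyldimethylsilyl)oxy]-1-[(1S,2R)-3,3-dimethyl-2-[(phenylsulfonyl)methyl]cyclobutyl]-5-methylhex-4-en-1-one, via acid chloride 11 (not isolated), via Grignard reagent 12 (not isolated)
Conditions: 10, (COCl)2 (1.2 equiv), DMF (cat.), CH2Cl2, 0 °C to rt, evaporate; separately 3, Mg, THF, rt; then both with Fe(acac)3 (3 mol %), THF, −78 °C
Reagents that add atoms: none
Why: Iron-catalysed acylation of an alkyl Grignard reagent with an acid chloride (Kumada-type acyl cross-coupling) is fast at −78 °C, stops at the ketone and tolerates the sulfone and the silyl ether, and C9 next to the new ketone already holds its thermodynamically preferred trans configuration.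

**Step 8**
Reactants: 13 (4E)-6-[(tert-butyldimethylsilyl)oxy]-1-[(1S,2R)-3,3-dimethyl-2-[(phenylsulfonyl)methyl]cyclobutyl]-5-methylhex-4-en-1-one
Product: 14 tert-butyl{[(2E)-6-[(1S,2R)-3,3-dimethyl-2-[(phenylsulfonyl)methyl]cyclobutyl]-2-methylhepta-2,6-dien-1-yl]oxy}dimethylsilane
Conditions: Ph3PCH3Br (2.5 equiv), KOtBu (2.4 equiv), THF, 0 °C to rt
Reagents that add atoms: methyltriphenylphosphonium bromide (as its ylide) C[P+](c1ccccc1)(c1ccccc1)c1ccccc1.[Br-]
Why: Wittig methylenation of the ketone installs the exocyclic methylene at C8, the non-stabilized ylide being too weak a base to deprotonate the sulfone.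

**Step 9**
Reactants: 14 tert-butyl{[(2E)-6-[(1S,2R)-3,3-dimethyl-2-[(phenylsulfonyl)methyl]cyclobutyl]-2-methylhepta-2,6-dien-1-yl]oxy}dimethylsilane
Product: 15 (1S,2R)-1-[(5E)-7-bromo-6-methylhepta-1,5-dien-2-yl]-3,3-dimethyl-2-[(phenylsulfonyl)methyl]cyclobutane
Conditions: Ph3PBr2 (1.5 equiv), CH2Cl2, 0 °C to rt
Reagents that add atoms: triphenylphosphine dibromide BrP(Br)(c1ccccc1)(c1ccccc1)c1ccccc1
Why: Ph3PBr2 converts the silyl ether directly to the bromide under neutral conditions (Appel-type oxyphosphonium formation, then SN2 at the primary allylic carbon), so the E geometry is kept.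

**Step 10**
Reactants: 15 (1S,2R)-1-[(5E)-7-bromo-6-methylhepta-1,5-dien-2-yl]-3,3-dimethyl-2-[(phenylsulfonyl)methyl]cyclobutane
Product: 16 (1R,4E,9S)-4,11,11-trimethyl-8-methylidene-2-(phenylsulfonyl)bicyclo[7.2.0]undec-4-ene (2-phenylsulfonyl-β-caryophyllene; both C2 epimers)
Conditions: LiN(iPr)2 (LDA, 1.3 equiv), THF/DMPU 10:1, 0.002 M, −78 °C, then slowly to 0 °C; aq. NH4Cl
Reagents that add atoms: none
Why: LDA removes a proton at C2 next to the sulfone, and the lithiated sulfonyl carbanion displaces the primary allylic bromide at C3 in an intramolecular SN2 reaction that forms the C2–C3 bond. The closest known reaction type is the intramolecular alkylation of α-sulfonyl carbanions by allylic halides, used to close medium and large carbocycles in terpene synthesis. The nine-membered ring closes in the 9-exo-tet mode. The only new stereocentre is C2, which should form as a mixture of epimers and is erased in step 11, while C1, C9 and the E-alkene are untouched because no allyl metal or allyl cation is involved. The step needs ring closure to beat oligomerization and SN2 at C3 to beat SN2′ at C5: the first is served by high dilution on a fast, irreversible alkylation and by the trans-fused cyclobutane, sp2 C8 and E-alkene, which leave six rotors in the chain; the second by the unhindered primary C3 against the secondary C5 flanked by the C4 methyl.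

**Step 11**
Reactants: 16 (1R,4E,9S)-4,11,11-trimethyl-8-methylidene-2-(phenylsulfonyl)bicyclo[7.2.0]undec-4-ene
Product: 17 (−)-β-caryophyllene, (1R,4E,9S)-4,11,11-trimethyl-8-methylidenebicyclo[7.2.0]undec-4-ene
Conditions: LiC10H8 (lithium naphthalenide, 0.5 M in THF, 4 equiv), THF, −78 °C; then MeOH
Reagents that add atoms: none
Why: Reductive desulfonylation as in Julia-type sequences, in which single-electron transfer cleaves the C2–S bond and the alkyl radical should be reduced to the alkyllithium faster than the cyclobutylcarbinyl system can open, protonation then giving the CH2 while the isolated alkenes are not reduced.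

**Step 12**
Reactants: 18 (2S)-2-methylbutanoic acid; 19 phloroglucinol
Product: 21 (2S)-2-methyl-1-(2,4,6-trihydroxyphenyl)butan-1-one, via (2S)-2-methylbutanoyl chloride 20 (not isolated)
Conditions: 18, (COCl)2, DMF (cat.), CH2Cl2, 0 °C to rt; then 19, AlCl3 (3.5 equiv), PhNO2/CH2Cl2, 0 °C to rt
Reagents that add atoms: none
Why: Friedel–Crafts C-acylation of the electron-rich, symmetrical phloroglucinol, run cold to limit enolization of the acyl chloride so that the (S) centre from 18 is retained.

**Step 13**
Reactants: 21 (2S)-2-methyl-1-(2,4,6-trihydroxyphenyl)butan-1-one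
Product: 22 3,5-dihydroxy-4,6,6-trimethyl-2-[(2S)-2-methylbutanoyl]cyclohexa-2,4-dien-1-one
Conditions: NaOMe (4 equiv), MeI (3.1 equiv), MeOH, 0 °C to rt
Reagents that add atoms: iodomethane CI
Why: Base-mediated dearomatizing C-methylation places three methyl groups on the two free ring carbons (one geminal pair), and the side-chain α-proton should stay because the ring is held as a delocalized enolate.

**Step 14**
Reactants: 17 (−)-β-caryophyllene; 22 3,5-dihydroxy-4,6,6-trimethyl-2-[(2S)-2-methylbutanoyl]cyclohexa-2,4-dien-1-one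
Product: 24 target CNP0591516.2 (dihydropyran fused across C4–C5 of the caryophyllane, O on C4 (4R), CH2 on C5 (5S), (1R,9S) ring fusion, (S)-2-methylbutanoyl enol-trione), via methylene trione 23 (not isolated)
Conditions: 22 (2 equiv), PhI(OAc)2 (1.2 equiv to 22), TEMPO (0.2 equiv to 22), THF, −78 °C to rt
Reagents that add atoms: none
Why: Oxidative dehydrogenation of the C-methyl β-triketone gives the α-methylene trione (an o-quinone methide analogue), which undergoes the biomimetic inverse-electron-demand hetero-Diels–Alder reaction with the strained E-C4=C5 alkene, where oxygen bonds to the tertiary C4 and CH2 to C5, suprafacial addition gives the trans methyl/hydrogen pair, and attack on the outer face of the major ring conformer should give the (4R,5S) isomer, the diastereomer from the minor conformer being removed by chromatography.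

**Compound list**
1 | 5-bromo-2-methylpent-2-ene | CC(C)=CCCBr | starting material
2 | (2E)-5-bromo-2-methylpent-2-en-1-ol | OC/C(C)=C/CCBr | intermediate
3 | [(2E)-5-bromo-2-methylpent-2-en-1-yl]oxy(tert-butyl)dimethylsilane | CC(C)(C)[Si](C)(C)OC/C(C)=C/CCBr | intermediate
4 | (5R)-5-[(1R,2S,5R)-menthyloxy]furan-2(5H)-one | O=C1C=C[C@@H](O1)O[C@@H]1C[C@H](C)CC[C@H]1C(C)C | starting material
5 | isobutene | CC(C)=C | starting material
6 | (1S,4R,5S)-6,6-dimethyl-4-[(1R,2S,5R)-menthyloxy]-3-oxabicyclo[3.2.0]heptan-2-one | O=C1O[C@@H](O[C@@H]3C[C@H](C)CC[C@H]3C(C)C)[C@H]2[C@@H]1CC2(C)C | intermediate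
7 | lithium (1S,2S)-2-formyl-3,3-dimethylcyclobutane-1-carboxylate (cis) | O=C[C@H]1[C@@H](C(=O)[O-])CC1(C)C.[Li+] | intermediate
8 | (1S,2R)-2-formyl-3,3-dimethylcyclobutane-1-carboxylic acid (trans) | O=C[C@@H]1[C@@H](C(=O)O)CC1(C)C | intermediate
9 | (1S,2R)-3,3-dimethyl-2-[(phenylsulfanyl)methyl]cyclobutane-1-carboxylic acid | c1ccccc1SC[C@@H]1[C@@H](C(=O)O)CC1(C)C | intermediate
10 | (1S,2R)-3,3-dimethyl-2-[(phenylsulfonyl)methyl]cyclobutane-1-carboxylic acid | O=S(=O)(c1ccccc1)C[C@@H]1[C@@H](C(=O)O)CC1(C)C | intermediate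
11 | (1S,2R)-3,3-dimethyl-2-[(phenylsulfonyl)methyl]cyclobutane-1-carbonyl chloride | O=S(=O)(c1ccccc1)C[C@@H]1[C@@H](C(=O)Cl)CC1(C)C | intermediate
12 | {(3E)-5-[(tert-butyldimethylsilyl)oxy]-4-methylpent-3-en-1-yl}magnesium bromide | CC(C)(C)[Si](C)(C)OC/C(C)=C/CC[Mg]Br | intermediate
13 | (4E)-6-[(tert-butyldimethylsilyl)oxy]-1-[(1S,2R)-3,3-dimethyl-2-[(phenylsulfonyl)methyl]cyclobutyl]-5-methylhex-4-en-1-one | O=S(=O)(c1ccccc1)C[C@@H]1[C@@H](C(=O)CC/C=C(\C)CO[Si](C)(C)C(C)(C)C)CC1(C)C | intermediate
14 | tert-butyl{[(2E)-6-[(1S,2R)-3,3-dimethyl-2-[(phenylsulfonyl)methyl]cyclobutyl]-2-methylhepta-2,6-dien-1-yl]oxy}dimethylsilane | O=S(=O)(c1ccccc1)C[C@@H]1[C@@H](C(=C)CC/C=C(\C)CO[Si](C)(C)C(C)(C)C)CC1(C)C | intermediate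
15 | (1S,2R)-1-[(5E)-7-bromo-6-methylhepta-1,5-dien-2-yl]-3,3-dimethyl-2-[(phenylsulfonyl)methyl]cyclobutane | O=S(=O)(c1ccccc1)C[C@@H]1[C@@H](C(=C)CC/C=C(\C)CBr)CC1(C)C | intermediate
16 | (1R,4E,9S)-4,11,11-trimethyl-8-methylidene-2-(phenylsulfonyl)bicyclo[7.2.0]undec-4-ene (C2 epimers) | C=C1CC/C=C(\C)CC(S(=O)(=O)c3ccccc3)[C@@H]2[C@@H]1CC2(C)C | intermediate
17 | (−)-β-caryophyllene | C=C1CC/C=C(\C)CC[C@@H]2[C@@H]1CC2(C)C | intermediate
18 | (2S)-2-methylbutanoic acid | CC[C@H](C)C(=O)O | starting material
19 | phloroglucinol | Oc1cc(O)cc(O)c1 | starting material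
20 | (2S)-2-methylbutanoyl chloride | CC[C@H](C)C(=O)Cl | intermediate
21 | (2S)-2-methyl-1-(2,4,6-trihydroxyphenyl)butan-1-one | CC[C@H](C)C(=O)c1c(O)cc(O)cc1O | intermediate
22 | 3,5-dihydroxy-4,6,6-trimethyl-2-[(2S)-2-methylbutanoyl]cyclohexa-2,4-dien-1-one | CC1=C(O)C(C)(C)C(=O)C(C(=O)[C@@H](C)CC)=C1O | intermediate
23 | 5-hydroxy-2,2-dimethyl-6-methylidene-4-[(2S)-2-methylbutanoyl]cyclohex-4-ene-1,3-dione | C=C1C(=O)C(C)(C)C(=O)C(C(=O)[C@@H](C)CC)=C1O | intermediate
24 | target CNP0591516.2 | C=C1CC[C@H]2CC3=C(O[C@]2(C)CC[C@@H]2[C@@H]1CC2(C)C)C(C)(C)C(=O)C(C(=O)[C@@H](C)CC)=C3O | target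

**Totals**
Total step count: 14. Longest linear sequence: 10 steps (3, 4, 5, 6, 7, 8, 9, 10, 11, 14, from 4).

**Steps most likely to fail**

Step 10. Intermolecular alkylation (oligomers) or attack at the far allyl terminus may outrun the nine-membered ring closure. The fallback moves the closure to a π-allyl manifold with a soft, doubly stabilized nucleophile, a Tsuji–Trost cyclization, which is known to favour attack at the less substituted allyl terminus and hence the larger ring. It sets out from 14: LiN(iPr)2 (2.2 equiv) and methyl chloroformate give the α-methoxycarbonyl sulfone F1; Bu4NF frees the allylic alcohol F2; methyl chloroformate and pyridine give the allylic methyl carbonate F3; Pd(PPh3)4 (zerovalent palladium, 5 mol %) with dppe in refluxing THF under slow addition should give the nine-membered sulfonyl ester F4; Krapcho demethoxycarbonylation (LiCl, wet DMSO, 130 °C) comes back to the route at 16. The alkene geometry would have to be confirmed at F4, since a π-allyl complex can isomerize.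

Step 3. The photocycloaddition may show poor facial selectivity and poor head-to-tail versus head-to-head orientation. The fallback is a stepwise polar [2+2] whose orientation is fixed by polarity and whose face is the one known for conjugate additions to this butenolide. It sets out from 4: heating with N,N-dimethyl-2-methylprop-1-en-1-amine in MeCN (enamine conjugate addition, then Mannich-type closure) gives the amino cyclobutane F5; MeI gives the ammonium salt F6; K2CO3 in MeCN (Hofmann-type elimination toward the lactone α-carbon) gives the cyclobutene lactone F7; H2 over Pd/C, delivered from the face away from the lactone ring, restores the cis fusion and comes back to the route at 6.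

Step 14. The oxidant may attack the strained alkene or the product enol, and the methylene trione may condense with itself before it is trapped. The fallback generates the same heterodiene without any oxidant. It sets out from 21: NaOMe and MeI (2 equiv) give the gem-dimethyl trione F8; F8, paraformaldehyde and 17 with NaOAc in AcOH at 80 °C undergo Knoevenagel condensation to 23 and the hetero-Diels–Alder reaction in the same flask, coming back to the route at 24.

**Further compounds**
F1 | step 10 | α-methoxycarbonyl derivative of 14 (CO2Me on the sulfone-bearing carbon, both epimers) | COC(=O)C(S(=O)(=O)c1ccccc1)[C@@H]1[C@@H](C(=C)CC/C=C(\C)CO[Si](C)(C)C(C)(C)C)CC1(C)C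
F2 | step 10 | allylic alcohol from F1 | COC(=O)C(S(=O)(=O)c1ccccc1)[C@@H]1[C@@H](C(=C)CC/C=C(\C)CO)CC1(C)C
F3 | step 10 | allylic methyl carbonate from F2 | COC(=O)C(S(=O)(=O)c1ccccc1)[C@@H]1[C@@H](C(=C)CC/C=C(\C)COC(=O)OC)CC1(C)C
F4 | step 10 | methyl (1R,4E,9S)-4,11,11-trimethyl-8-methylidene-2-(phenylsulfonyl)bicyclo[7.2.0]undec-4-ene-2-carboxylate | C=C1CC/C=C(\C)CC(C(=O)OC)(S(=O)(=O)c3ccccc3)[C@@H]2[C@@H]1CC2(C)C
F5 | step 3 | 7-(dimethylamino)-6,6-dimethyl-4-[(1R,2S,5R)-menthyloxy]-3-oxabicyclo[3.2.0]heptan-2-one | O=C1O[C@@H](O[C@@H]3C[C@H](C)CC[C@H]3C(C)C)[C@H]2[C@@H]1C(N(C)C)C2(C)C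
F6 | step 3 | trimethylammonium iodide of F5 | O=C1O[C@@H](O[C@@H]3C[C@H](C)CC[C@H]3C(C)C)[C@H]2[C@@H]1C([N+](C)(C)C)C2(C)C.[I-]
F7 | step 3 | 6,6-dimethyl-4-[(1R,2S,5R)-menthyloxy]-3-oxabicyclo[3.2.0]hept-1(7)-en-2-one | O=C1O[C@@H](O[C@@H]3C[C@H](C)CC[C@H]3C(C)C)[C@H]2C1=CC2(C)C
F8 | step 14 | 3,5-dihydroxy-6,6-dimethyl-2-[(2S)-2-methylbutanoyl]cyclohexa-2,4-dien-1-one | CC[C@H](C)C(=O)C1=C(O)C=C(O)C(C)(C)C1=O
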